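**Retrosynthetic overview**

1. Feature: in the 11-membered carbocycle (C1 = CMe2, C2–C4 = CH2, C5/C6 = epoxide with Me on C5, C7–C8 = CH2, C9 = C–CO2H, C10 = CH, C11 = CHOBz) the C11 carbinol lies between quaternary C1 and the C9=C10 enoate, which is the pattern of a reverse-prenyl adduct of a 4-oxobut-2-enoate.
2. Target ⇒ benzoylation, ester hydrolysis and C2=C3 saturation ⇒ (11R) hydroxy ester with E C2=C3 ⇒ C11 fixed by oxidation and reagent-controlled reduction ⇒ C1–C11 disconnection: intramolecular Pd/InI umpolung allylation of the C11 enal by the C1 tertiary allylic carbonate.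
3. Open-chain precursor ⇒ C2=C3 by cross-metathesis with 2-methylbut-3-en-2-ol; C5/C6 epoxide by Shi epoxidation with the enantiomeric catalyst; C9=C10 by Horner–Wadsworth–Emmons olefination; C8–C9 by phosphonoacetate alkylation; E C5=C6 by carboalumination of pent-1-en-4-yne and oxirane opening.
4. Ring order: the oxirane first (step 5), then the 11-membered carbocycle (step 10).

Key step: step 10

Assumption: the ring numbering above is used for the open-chain intermediates as well, which makes the target (5S,6S,9E,11R); pent-1-en-4-yne and the L-fructose-derived epoxidation ketone are taken as purchasable.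

**Route**

Step 1
Reactants: 1 pent-1-en-4-yne; 2 oxirane
Product: 5 (3E)-4-methylhepta-3,6-dien-1-ol, via alkenylalane 3 (not isolated), via lithium alkenylalanate 4 (not isolated)
Conditions: Me3Al (2 equiv), Cp2ZrCl2 (0.25 equiv), CH2Cl2, 0 °C → rt; volatiles removed; n-BuLi, THF/hexane, −30 °C; then 2, −30 → 0 °C; aq. potassium sodium tartrate
Reagents that add atoms: trimethylaluminium, C[Al](C)C
Why: Negishi zirconium-catalysed methylalumination adds CH3 and Al syn across the terminal alkyne with CH3 on the internal carbon while the monosubstituted alkene is left alone, and the alkenylalanate made with n-BuLi opens oxirane with retention at the alkenyl carbon, so the future C5=C6 alkene is fixed as E.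

Step 2
Reactants: 5 (3E)-4-methylhepta-3,6-dien-1-ol
Product: 6 (4E)-7-iodo-4-methylhepta-1,4-diene
Conditions: I2, PPh3, imidazole, CH2Cl2, 0 °C
Reagents that add atoms: iodine, II
Why: Appel iodination converts the primary alcohol into the iodide by SN2 displacement of the oxyphosphonium ion under conditions that leave both alkenes untouched.

Step 3
Reactants: 6 (4E)-7-iodo-4-methylhepta-1,4-diene; 7 trimethyl phosphonoacetate
Product: 8 methyl (5E)-2-(dimethoxyphosphoryl)-6-methylnona-5,8-dienoate (racemic at C2 of the ester)
Conditions: NaH, 7 (2.5 equiv), DMF, 0 → 60 °C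
Reagents that add atoms: none
Why: Alkylation of the sodium salt of the phosphonoacetate, a soft stabilised carbanion used in excess to suppress dialkylation, with an unhindered primary iodide is a standard SN2 carbon–carbon bond formation that favours substitution over elimination.

Step 4
Reactants: 8 methyl (5E)-2-(dimethoxyphosphoryl)-6-methylnona-5,8-dienoate; 9 (tert-butyldimethylsilyloxy)acetaldehyde
Product: 10 methyl (2E,5E)-2-[2-(tert-butyldimethylsilyloxy)ethylidene]-6-methylnona-5,8-dienoate
Conditions: NaH, THF, 0 °C; then 9, 0 °C → rt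
Reagents that add atoms: none
Why: Horner–Wadsworth–Emmons olefination of an α-alkyl phosphonoacetate with an unhindered aldehyde should favour the isomer with CH2OTBS trans to CO2Me (E, C8 and C11 cis), and any Z isomer is separable and would in any case be purged as a butenolide after step 8.

Step 5
Reactants: 10 methyl (2E,5E)-2-[2-(tert-butyldimethylsilyloxy)ethylidene]-6-methylnona-5,8-dienoate
Product: 11 methyl (2E)-4-(tert-butyldimethylsilyloxy)-2-{2-[(2S,3S)-3-methyl-3-(prop-2-en-1-yl)oxiran-2-yl]ethyl}but-2-enoate
Conditions: L-fructose-derived ketone 1,2:4,5-di-O-isopropylidene-β-L-erythro-2,3-hexodiulo-2,6-pyranose (0.3 equiv), KHSO5 (as Oxone, 1.4 equiv), K2CO3, Bu4NHSO4, MeCN/CH2(OMe)2, aq. Na2B4O7/Na2EDTA buffer, 0 °C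
Reagents that add atoms: potassium peroxymonosulfate, [K+].[O-]S(=O)(=O)OO
Why: Shi asymmetric epoxidation in which the chiral dioxirane reaches the E-trisubstituted C5=C6 alkene through the spiro transition state; the D-fructose-derived ketone gives R,R epoxides from such alkenes, so its enantiomer sets (5S,6S), while the monosubstituted alkene and the electron-poor enoate react far more slowly.

Step 6
Reactants: 11 the (5S,6S)-epoxy triene silyl ether; 12 2-methylbut-3-en-2-ol
Product: 13 methyl (2E)-4-(tert-butyldimethylsilyloxy)-2-{2-[(2S,3S)-3-[(2E)-4-hydroxy-4-methylpent-2-en-1-yl]-3-methyloxiran-2-yl]ethyl}but-2-enoate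
Conditions: 12 (5 equiv), second-generation Grubbs catalyst RuCl2(=CHPh)(PCy3)(H2IMes) (5 mol %), CH2Cl2, 40 °C
Reagents that add atoms: none
Why: Olefin cross-metathesis between a terminal alkene and an excess of the slowly homodimerising tertiary allylic alcohol should give the E disubstituted C2=C3 alkene, the trisubstituted enoate and the epoxide being inert to the ruthenium carbene.

Step 7
Reactants: 13 the tertiary allylic alcohol
Product: 14 methyl (2E)-4-(tert-butyldimethylsilyloxy)-2-{2-[(2S,3S)-3-[(2E)-4-(methoxycarbonyloxy)-4-methylpent-2-en-1-yl]-3-methyloxiran-2-yl]ethyl}but-2-enoate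
Conditions: LiN(SiMe3)2 (1.05 equiv), THF, −78 °C; ClCO2Me, −78 → 0 °C
Reagents that add atoms: methyl chloroformate, COC(=O)Cl
Why: The tertiary alkoxide formed with one equivalent of a non-nucleophilic amide base is acylated by the chloroformate at low temperature, the usual way to carbonates of hindered tertiary allylic alcohols, the OH being far more acidic than any C–H of the enoate.

Step 8
Reactants: 14 the tertiary allylic methyl carbonate silyl ether
Product: 15 methyl (2E)-4-hydroxy-2-{2-[(2S,3S)-3-[(2E)-4-(methoxycarbonyloxy)-4-methylpent-2-en-1-yl]-3-methyloxiran-2-yl]ethyl}but-2-enoate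
Conditions: Bu4NF, AcOH (1:1), THF, 0 °C → rt
Reagents that add atoms: none
Why: Fluoride cleaves the primary allylic silyl ether while the acetic acid buffer keeps the medium too weakly basic to harm the carbonate or the ester, and because CH2OH is trans to CO2Me no butenolide can form.

Step 9
Reactants: 15 the primary allylic alcohol
Product: 16 methyl (2E)-2-{2-[(2S,3S)-3-[(2E)-4-(methoxycarbonyloxy)-4-methylpent-2-en-1-yl]-3-methyloxiran-2-yl]ethyl}-4-oxobut-2-enoate (open-chain epoxy enal, key-step precursor)
Conditions: Dess–Martin periodinane, NaHCO3, CH2Cl2, 0 °C → rt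
Reagents that add atoms: none
Why: Dess–Martin oxidation of a primary allylic alcohol to the enal under bicarbonate buffer is mild enough for the epoxide and the tertiary allylic carbonate, and the aldehyde has no α-hydrogen through which it could isomerise.

Step 10
Reactants: 16 the open-chain epoxy enal carbonate
Product: 18 methyl (2E,5S,6S,9E)-5,6-epoxy-11-hydroxy-1,1,5-trimethylcycloundeca-2,9-diene-9-carboxylate as both C11 epimers, via allylindium 17 (not isolated)
Conditions: Pd(PPh3)4 (10 mol %), InI (2 equiv), THF, rt, 16 added by syringe pump over 12 h (final 2 mM); aq. NH4Cl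
Reagents that add atoms: none
Why: Proposed new method: zerovalent palladium ionises the tertiary allylic carbonate (loss of CO2 and methoxide) to a π-allylpalladium complex over C1–C3, monovalent indium (InI) transmetalates it reductively to the σ-allylindium 17 bound at the less substituted C3, and 17 adds through its CMe2 terminus C1 to the C11 aldehyde in a six-membered chair transition state (SE2′). The closest known reactions are the intermolecular Pd/InI umpolung allylation of aldehydes by allylic carbonates and the Nozaki–Hiyama reverse prenylation, both of which deliver the disubstituted allyl terminus to the carbonyl; new here is the use as an 11-membered ring closure that creates a quaternary carbon. The carbocycle closes by C1–C11 bond formation, exo at the carbonyl (11-exo-trig) with allylic transposition, so the C2=C3 alkene (expected E from the chair, its geometry being erased in step 13) ends up inside the ring, and slow addition at high dilution counters oligomerisation. C11 is the only new stereocentre and neither the remote C5/C6 epoxide nor the achiral allylindium can be relied on to choose its face, so 18 is carried on as both epimers (one of them is 20) and C11 is fixed by reagent control in steps 11 and 12. The step needs attack through C1 and not C3 (11- versus 9-membered ring) and carbonyl addition ahead of β-hydride loss from the π-allyl; the preference of γ,γ-dimethylallylindium species for γ-attack, the ester-activated aldehyde without α-hydrogen, and an epoxide that is not allylic and is therefore left alone by zerovalent palladium should secure this.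

Step 11
Reactants: 18 the macrocyclic alcohol as both C11 epimers
Product: 19 methyl (2E,5S,6S,9E)-5,6-epoxy-1,1,5-trimethyl-11-oxocycloundeca-2,9-diene-9-carboxylate
Conditions: Dess–Martin periodinane, NaHCO3, CH2Cl2, rt
Reagents that add atoms: none
Why: Dess–Martin oxidation converts both C11 epimers into one enone and so erases the uncontrolled stereocentre, and because C1 is quaternary the β,γ-alkene C2=C3 cannot move into conjugation.

Step 12
Reactants: 19 the macrocyclic enone
Product: 20 methyl (2E,5S,6S,9E,11R)-5,6-epoxy-11-hydroxy-1,1,5-trimethylcycloundeca-2,9-diene-9-carboxylate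
Conditions: (S)-2-methyl-CBS-oxazaborolidine (0.5 equiv), catecholborane (2 equiv), toluene, −78 → −40 °C; MeOH, then pH 7 buffer
Reagents that add atoms: none
Why: Corey–Bakshi–Shibata reduction of an enone, in which the oxazaborolidine binds the C11 carbonyl anti to the larger flank, taken to be the fully substituted C1 (the same ranking as for tert-butyl methyl ketone) with the sp2 C10–H flank as the smaller, so the (S)-catalyst should deliver hydride to the face that gives (11R), and catecholborane as hydride source avoids hydroboration of C2=C3.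

Step 13
Reactants: 20 the (11R)-hydroxy diene ester
Product: 21 methyl (5S,6S,9E,11R)-5,6-epoxy-11-hydroxy-1,1,5-trimethylcycloundec-9-ene-9-carboxylate
Conditions: 2-nitrobenzenesulfonylhydrazide, Et3N, CH2Cl2, rt (repeated charges)
Reagents that add atoms: none
Why: Diimide generated from the sulfonylhydrazide transfers H2 in a concerted syn fashion and is fastest with strained, less substituted alkenes, so the E-1,2-disubstituted C2=C3 bond of the medium ring should be reduced ahead of the trisubstituted conjugated C9=C10 bond, with no hydrogenolysis of the epoxide or of the allylic C–O bond.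

Step 14
Reactants: 21 the saturated (11R)-hydroxy ester
Product: 22 (5S,6S,9E,11R)-5,6-epoxy-11-hydroxy-1,1,5-trimethylcycloundec-9-ene-9-carboxylic acid
Conditions: LiOH·H2O, THF/MeOH/H2O, rt; then 0.5 M HCl to pH 4, 0 °C
Reagents that add atoms: lithium hydroxide, [Li+].[OH-]
Why: Saponification of the methyl ester with LiOH leaves the epoxide and the stereocentres untouched, and since C11–OH is trans to the carboxyl across C9=C10 the hydroxy acid cannot lactonise.

Step 15
Reactants: 22 the hydroxy acid
Product: 24 (5S,6S,9E,11R)-11-(benzoyloxy)-5,6-epoxy-1,1,5-trimethylcycloundec-9-ene-9-carboxylic acid (CNP0377917.2), via mixed benzoic anhydride 23 (not isolated)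
Conditions: BzCl (3 equiv), pyridine, DMAP (cat.), CH2Cl2, 0 °C → rt; then pyridine/H2O, rt; pH 4 work-up
Reagents that add atoms: benzoyl chloride, O=C(Cl)c1ccccc1
Why: DMAP-catalysed acylation with excess benzoyl chloride benzoylates the hindered C11–OH with retention and at the same time turns the acid into a mixed benzoic anhydride, which aqueous pyridine hydrolyses back to the free acid while the benzoate ester stays.

**Compound list**

1 | pent-1-en-4-yne | C=CCC#C | starting material
2 | oxirane | C1CO1 | starting material
3 | dimethyl[(1E)-2-methylpenta-1,4-dien-1-yl]alane | C=CC/C(C)=C/[Al](C)C | intermediate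
4 | lithium butyl(dimethyl)[(1E)-2-methylpenta-1,4-dien-1-yl]aluminate | C=CC/C(C)=C/[Al-](C)(C)CCCC.[Li+] | intermediate
5 | (3E)-4-methylhepta-3,6-dien-1-ol | C=CC/C(C)=C/CCO | intermediate
6 | (4E)-7-iodo-4-methylhepta-1,4-diene | C=CC/C(C)=C/CCI | intermediate
7 | trimethyl phosphonoacetate | COC(=O)CP(=O)(OC)OC | starting material
8 | methyl (5E)-2-(dimethoxyphosphoryl)-6-methylnona-5,8-dienoate | C=CC/C(C)=C/CCC(C(=O)OC)P(=O)(OC)OC | intermediate
9 | (tert-butyldimethylsilyloxy)acetaldehyde | CC(C)(C)[Si](C)(C)OCC=O | starting material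
10 | methyl (2E,5E)-2-[2-(tert-butyldimethylsilyloxy)ethylidene]-6-methylnona-5,8-dienoate | C=CC/C(C)=C/CC/C(C(=O)OC)=C\CO[Si](C)(C)C(C)(C)C | intermediate
11 | methyl (2E)-4-(tert-butyldimethylsilyloxy)-2-{2-[(2S,3S)-3-methyl-3-(prop-2-en-1-yl)oxiran-2-yl]ethyl}but-2-enoate | C=CC[C@]1(C)O[C@H]1CC/C(C(=O)OC)=C\CO[Si](C)(C)C(C)(C)C | intermediate
12 | 2-methylbut-3-en-2-ol | CC(C)(O)C=C | starting material
13 | methyl (2E)-4-(tert-butyldimethylsilyloxy)-2-{2-[(2S,3S)-3-[(2E)-4-hydroxy-4-methylpent-2-en-1-yl]-3-methyloxiran-2-yl]ethyl}but-2-enoate | CC(C)(O)/C=C/C[C@]1(C)O[C@H]1CC/C(C(=O)OC)=C\CO[Si](C)(C)C(C)(C)C | intermediate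
14 | methyl (2E)-4-(tert-butyldimethylsilyloxy)-2-{2-[(2S,3S)-3-[(2E)-4-(methoxycarbonyloxy)-4-methylpent-2-en-1-yl]-3-methyloxiran-2-yl]ethyl}but-2-enoate | COC(=O)OC(C)(C)/C=C/C[C@]1(C)O[C@H]1CC/C(C(=O)OC)=C\CO[Si](C)(C)C(C)(C)C | intermediate
15 | methyl (2E)-4-hydroxy-2-{2-[(2S,3S)-3-[(2E)-4-(methoxycarbonyloxy)-4-methylpent-2-en-1-yl]-3-methyloxiran-2-yl]ethyl}but-2-enoate | COC(=O)OC(C)(C)/C=C/C[C@]1(C)O[C@H]1CC/C(C(=O)OC)=C\CO | intermediate
16 | methyl (2E)-2-{2-[(2S,3S)-3-[(2E)-4-(methoxycarbonyloxy)-4-methylpent-2-en-1-yl]-3-methyloxiran-2-yl]ethyl}-4-oxobut-2-enoate | COC(=O)OC(C)(C)/C=C/C[C@]1(C)O[C@H]1CC/C(C(=O)OC)=C\C=O | intermediate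
17 | C3-bound allylindium iodide methoxide of 16 (trivalent indium, C3 configuration undefined) | CO[In](I)C(C=C(C)C)C[C@]1(C)O[C@H]1CC/C(C(=O)OC)=C\C=O | intermediate
18 | methyl (2E,5S,6S,9E)-5,6-epoxy-11-hydroxy-1,1,5-trimethylcycloundeca-2,9-diene-9-carboxylate, both C11 epimers | CC1(C)/C=C/C[C@]2(C)O[C@H]2CC/C(C(=O)OC)=C\C1O | intermediate
19 | methyl (2E,5S,6S,9E)-5,6-epoxy-1,1,5-trimethyl-11-oxocycloundeca-2,9-diene-9-carboxylate | CC1(C)/C=C/C[C@]2(C)O[C@H]2CC/C(C(=O)OC)=C\C1=O | intermediate
20 | methyl (2E,5S,6S,9E,11R)-5,6-epoxy-11-hydroxy-1,1,5-trimethylcycloundeca-2,9-diene-9-carboxylate | CC1(C)/C=C/C[C@]2(C)O[C@H]2CC/C(C(=O)OC)=C\[C@H]1O | intermediate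
21 | methyl (5S,6S,9E,11R)-5,6-epoxy-11-hydroxy-1,1,5-trimethylcycloundec-9-ene-9-carboxylate | CC1(C)CCC[C@]2(C)O[C@H]2CC/C(C(=O)OC)=C\[C@H]1O | intermediate
22 | (5S,6S,9E,11R)-5,6-epoxy-11-hydroxy-1,1,5-trimethylcycloundec-9-ene-9-carboxylic acid | CC1(C)CCC[C@]2(C)O[C@H]2CC/C(C(=O)O)=C\[C@H]1O | intermediate
23 | benzoic (5S,6S,9E,11R)-11-(benzoyloxy)-5,6-epoxy-1,1,5-trimethylcycloundec-9-ene-9-carboxylic anhydride | CC1(C)CCC[C@]2(C)O[C@H]2CC/C(C(=O)OC(=O)c3ccccc3)=C\[C@H]1OC(=O)c1ccccc1 | intermediate
24 | (5S,6S,9E,11R)-11-(benzoyloxy)-5,6-epoxy-1,1,5-trimethylcycloundec-9-ene-9-carboxylic acid (CNP0377917.2) | CC1(C)CCC[C@]2(C)O[C@H]2CC/C(C(=O)O)=C\[C@H]1OC(=O)c1ccccc1 | target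

**Step count and risks**

Total step count: 15. Longest linear sequence: 15 steps, from pent-1-en-4-yne (1) to 24.

Steps most likely to fail:

1. Step 10 (ring closure by the allylindium). The chain may oligomerise instead of closing, the π-allyl may lose a β-hydrogen to give a 1,3-diene, or closure may occur through C3 to the nine-membered ring. The fallback uses known reactions only: the C1–C11 bond is made intermolecularly and the ring is closed at C2=C3 by metathesis. It sets out from 11.
   - Bu4NF/AcOH should give methyl (2E)-4-hydroxy-2-{2-[(2S,3S)-3-methyl-3-(prop-2-en-1-yl)oxiran-2-yl]ethyl}but-2-enoate F1.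
   - Dess–Martin periodinane/NaHCO3 should give the corresponding 4-oxobut-2-enoate F2.
   - Brown reverse prenylation adds the CMe2 terminus to the si face of the aldehyde and should give the (11R)-carbinol with a 1,1-dimethylallyl group, methyl (2E,4R)-4-hydroxy-5,5-dimethyl-2-{2-[(2S,3S)-3-methyl-3-(prop-2-en-1-yl)oxiran-2-yl]ethyl}hepta-2,6-dienoate F3. The reagent is the B-prenyldiisopinocampheylborane made from (−)-Ipc2BOMe (from (+)-α-pinene) and prenylpotassium KCH2CH=CMe2, in Et2O at −78 °C with ethanolamine work-up.
   - Ring-closing metathesis of the two terminal alkenes of F3 (second-generation Grubbs catalyst, high dilution, refluxing CH2Cl2 or toluene) should close the 11-membered ring at C2=C3. It should give 20 and/or its C2=C3 Z isomer, methyl (2Z,5S,6S,9E,11R)-5,6-epoxy-11-hydroxy-1,1,5-trimethylcycloundeca-2,9-diene-9-carboxylate F4.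
   - Both are saturated under the conditions of step 13, so the fallback comes back to the route at 21. It sets C11 by reagent control and makes steps 11 and 12 unnecessary.

2. Step 12 (face selection at C11). The simple size ranking of the two carbonyl flanks (quaternary C1 against the cis-substituted alkenyl C10) may not hold in a conformationally biased medium ring, giving poor or reversed selectivity or a slow reduction. The fallback replaces asymmetric induction by separation and recycling, and sets out from 18. The two C11 epimers are diastereomers and are separated by chromatography into 20 and methyl (2E,5S,6S,9E,11S)-5,6-epoxy-11-hydroxy-1,1,5-trimethylcycloundeca-2,9-diene-9-carboxylate F5. F5 alone is oxidised under the conditions of step 11 to 19 and reduced without a chiral reagent (Luche reduction: NaBH4, CeCl3·7H2O, MeOH, −40 °C) back to the pair 18 for another separation. Material is funnelled in this way to 20, where the route continues.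

3. Step 13 (site selectivity of the alkene reduction). Diimide may also reduce the electron-poor conjugated C9=C10 bond, or react sluggishly at the C2=C3 bond next to the quaternary carbon. The fallback changes from stoichiometric diimide transfer to catalytic homogeneous hydrogenation on RhCl(PPh3)3 (H2 1 atm, benzene/EtOH, rt). This catalyst binds the alkene and selects by substitution (1,2-disubstituted far ahead of trisubstituted, conjugated trisubstituted esters inert) and does not hydrogenolyse epoxides. It sets out from 20 and comes back at 21, and makes no compound outside the list (F0).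

**Further compounds**

F1 | step 10 | methyl (2E)-4-hydroxy-2-{2-[(2S,3S)-3-methyl-3-(prop-2-en-1-yl)oxiran-2-yl]ethyl}but-2-enoate | C=CC[C@]1(C)O[C@H]1CC/C(C(=O)OC)=C\CO
F2 | step 10 | methyl (2E)-2-{2-[(2S,3S)-3-methyl-3-(prop-2-en-1-yl)oxiran-2-yl]ethyl}-4-oxobut-2-enoate | C=CC[C@]1(C)O[C@H]1CC/C(C(=O)OC)=C\C=O
F3 | step 10 | methyl (2E,4R)-4-hydroxy-5,5-dimethyl-2-{2-[(2S,3S)-3-methyl-3-(prop-2-en-1-yl)oxiran-2-yl]ethyl}hepta-2,6-dienoate | C=CC[C@]1(C)O[C@H]1CC/C(C(=O)OC)=C\[C@@H](O)C(C)(C)C=C
F4 | step 10 | methyl (2Z,5S,6S,9E,11R)-5,6-epoxy-11-hydroxy-1,1,5-trimethylcycloundeca-2,9-diene-9-carboxylate | CC1(C)/C=C\C[C@]2(C)O[C@H]2CC/C(C(=O)OC)=C\[C@H]1O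
F5 | step 12 | methyl (2E,5S,6S,9E,11S)-5,6-epoxy-11-hydroxy-1,1,5-trimethylcycloundeca-2,9-diene-9-carboxylate | CC1(C)/C=C/C[C@]2(C)O[C@H]2CC/C(C(=O)OC)=C\[C@@H]1O
F0 | step 13 | none | none
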